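**Retrosynthetic overview**
- Last bond: the aryl ether C–O bond of the pyran ring, closed on a secondary carbinol with retention through participation of the homoallylic ring alkene (new method).
- The carbinol and the neighbouring quaternary carbon come from one cyclopentanone: hydride to C=O and methyl to its enolate (methyl last), after the benzylic C–C bond is made by an enamine / o-quinone methide [4+2] with the formylated phloroglucinol and the C5 aldehyde.
- The spiro-cyclopentanone comes from a quaternary pent-4-enal by rhodium hydroacylation; its quaternary centre comes from deconjugative allylation of a cyclohexene carbaldehyde.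
- That enal comes from a chiral-pool menthane ketone (methyl stereocentre) by chloroformylation and hydrodechlorination.
- Ring order: cyclohexene (chiral pool) → spiro-cyclopentanone → arene attached → pyran last.

Assumption: the four building blocks named below as starting materials are catalogue compounds (the formylated phloroglucinol is otherwise one Vilsmeier step from phloroglucinol).
Locants: the spiro[4.5]decane numbering of the spiro ketone is kept for all later compounds (C1 = carbonyl/carbinol/O-bearing carbon, C2, C5 = spiro atom, C6=C7 alkene, C10 = CHMe); C1″ is the benzylic carbon carrying the isobutyl group. "C6 face" and "C10 face" mean the faces of the five-membered ring syn to C6 (vinyl CH) and to C10 (CHMe).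

**Step 1**
Reactants: 1 (−)-menthone, (2S,5R)-5-methyl-2-(propan-2-yl)cyclohexan-1-one
Product: 2 (3S,6R)-2-chloro-6-methyl-3-(propan-2-yl)cyclohex-1-ene-1-carbaldehyde
Conditions: POCl3, DMF, CH2Cl2, 0 → 60 °C; aq. NaOAc
Reagents that add atoms: N,N-dimethylformamide, CN(C)C=O; phosphoryl chloride, O=P(Cl)(Cl)Cl; water, O
Why: Vilsmeier–Haack–Arnold chloroformylation: the ketone is formylated at its only α-CH2 and the carbonyl carbon becomes the vinyl chloride; the methyl stereocentre (β to the ketone) is untouched and C3 is irrelevant because it becomes sp2 in step 3.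

**Step 2**
Reactants: 2 (3S,6R)-2-chloro-6-methyl-3-(propan-2-yl)cyclohex-1-ene-1-carbaldehyde
Product: 3 (3S,6R)-6-methyl-3-(propan-2-yl)cyclohex-1-ene-1-carbaldehyde
Conditions: Pd(OAc)2 (5 mol%), PPh3, HCO2H, Et3N, DMF, 80 °C
Reagents that add atoms: none
Why: Palladium-catalysed formate hydrogenolysis: the β-acyl-activated vinyl chloride adds oxidatively to zerovalent palladium, formate delivers hydride with loss of CO2, and reductive elimination gives the enal.

**Step 3**
Reactants: 3 (3S,6R)-6-methyl-3-(propan-2-yl)cyclohex-1-ene-1-carbaldehyde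
Product: 4 (1R,6R)-6-methyl-3-(propan-2-yl)-1-(prop-2-en-1-yl)cyclohex-2-ene-1-carbaldehyde
Conditions: KH, THF, 0 °C; allyl bromide, 0 °C → rt
Reagents that add atoms: allyl bromide, C=CCBr
Why: Deconjugative α-alkylation of the potassium dienolate (γ-deprotonation at C3): allylic 1,3-strain makes the C6 methyl pseudo-axial, so allyl enters anti to it and sets the quaternary centre (R, formyl cis to the methyl) while the alkene moves to the C2=C3 position required in the target.

**Step 4**
Reactants: 4 (1R,6R)-6-methyl-3-(propan-2-yl)-1-(prop-2-en-1-yl)cyclohex-2-ene-1-carbaldehyde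
Product: 5 (5R,10R)-10-methyl-7-(propan-2-yl)spiro[4.5]dec-6-en-1-one
Conditions: [Rh(dppe)]ClO4 (5 mol%), CH2Cl2, rt
Reagents that add atoms: none
Why: Intramolecular hydroacylation of a 2,2-disubstituted pent-4-enal by a cationic monovalent rhodium diphosphine catalyst (acyl–Rh–H, alkene insertion, reductive elimination); the quaternary α-carbon suppresses decarbonylation and no stereocentre is formed or touched.

**Step 5**
Reactants: 5 (5R,10R)-10-methyl-7-(propan-2-yl)spiro[4.5]dec-6-en-1-one; 6 2,4,6-trihydroxybenzene-1,3-dicarbaldehyde; 7 3-methylbutanal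
Product: 11 2,4,6-trihydroxy-5-{(1R)-3-methyl-1-[(2R,5R,10R)-10-methyl-1-oxo-7-(propan-2-yl)spiro[4.5]dec-6-en-2-yl]butyl}benzene-1,3-dicarbaldehyde, via enamine 8 (not isolated), via quinone methide 9 (not isolated), via aminal 10 (not isolated)
Conditions: pyrrolidine (1.3 equiv), p-TsOH·H2O (cat.), PhMe, Dean–Stark; then 6, 7, MeCN, 0 °C → rt; aq. citric acid
Reagents that add atoms: water, O
Why: Enamine / o-quinone methide inverse-demand hetero-Diels–Alder (9 arises by Knoevenagel condensation of 6 with 7): 9 adds to the enamine on the less hindered C6 face with the amino group endo, which sets C1″ as R; hydrolysis of aminal 10 gives the ketone, whose C2 centre (R as formed) is epimerisable and is erased in step 6.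

**Step 6**
Reactants: 11 2,4,6-trihydroxy-5-{(1R)-3-methyl-1-[(2R,5R,10R)-10-methyl-1-oxo-7-(propan-2-yl)spiro[4.5]dec-6-en-2-yl]butyl}benzene-1,3-dicarbaldehyde
Product: 13 2,4,6-trihydroxy-5-{(1R)-1-[(1R,2S,5R,10R)-1-hydroxy-2,10-dimethyl-7-(propan-2-yl)spiro[4.5]dec-6-en-2-yl]-3-methylbutyl}benzene-1,3-dicarbaldehyde, via methylated ketone 12 (not isolated)
Conditions: KN(SiMe3)2 (4.3 equiv), THF–DMPU, −78 °C; MeI (1.05 equiv), −78 → −40 °C; then LiAlH4 (1.5 equiv), −40 → 0 °C; aq. HCl
Reagents that add atoms: iodomethane, CI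
Why: Polyanion enolate alkylation then hydride reduction in one pot: the tetra-anion is methylated at its only carbanionic site from the C6 face, which is also anti to the aryl group in the allylic-strain-minimised rotamer (sets C2 as S, benzylic carbon pushed to the C10 face); the phenoxide-conjugated formyl groups are shielded as vinylogous carboxylates while LiAlH4 attacks the neopentylic ketone from the methyl-bearing C6 face (sets C1 as R, hydroxyl anti to C6).

**Step 7**
Reactants: 13 2,4,6-trihydroxy-5-{(1R)-1-[(1R,2S,5R,10R)-1-hydroxy-2,10-dimethyl-7-(propan-2-yl)spiro[4.5]dec-6-en-2-yl]-3-methylbutyl}benzene-1,3-dicarbaldehyde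
Product: 14 CNP0121396.1, the cis-fused chroman (1R,2S,5R,10R,1″R)
Conditions: (CF3SO2)2NH (5 mol%), (CF3)2CHOH–CH2Cl2 (1:4), −20 → 0 °C
Reagents that add atoms: none
Why: Proposed new method: acid-catalysed dehydrative cyclo-etherification with retention at a carbinol flanked by two quaternary carbons, driven by homoallylic participation: loss of water from C1 is assisted by backside overlap of the C6=C7 π bond (anti to the hydroxyl), giving a cyclopropylcarbinyl (cubebyl-type) cation with the charge at tertiary C7 instead of an unassisted secondary cation; the tethered, acidic phenol oxygen can reach only C1 (six-membered ring) and attacks anti to the C1–C6 partial bond, so the C–O bond forms on the face the hydroxyl left (double inversion, C1 stays R, cis-fused pyran) and the alkene is returned; the closest known reaction type is the cholesteryl / 3,5-cyclosteroid homoallylic substitution with retention, which has not been used for ring-closing aryl ether formation at such a centre.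

**Compound list**
1 | (−)-menthone, (2S,5R)-5-methyl-2-(propan-2-yl)cyclohexan-1-one | O=C1C[C@H](C)CC[C@H]1C(C)C | starting material
2 | (3S,6R)-2-chloro-6-methyl-3-(propan-2-yl)cyclohex-1-ene-1-carbaldehyde | O=CC1=C(Cl)[C@H](C(C)C)CC[C@H]1C | intermediate
3 | (3S,6R)-6-methyl-3-(propan-2-yl)cyclohex-1-ene-1-carbaldehyde | O=CC1=C[C@H](C(C)C)CC[C@H]1C | intermediate
4 | (1R,6R)-6-methyl-3-(propan-2-yl)-1-(prop-2-en-1-yl)cyclohex-2-ene-1-carbaldehyde | O=C[C@@]1(CC=C)C=C(C(C)C)CC[C@H]1C | intermediate
5 | (5R,10R)-10-methyl-7-(propan-2-yl)spiro[4.5]dec-6-en-1-one | O=C1CCC[C@@]12C=C(C(C)C)CC[C@H]2C | intermediate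
6 | 2,4,6-trihydroxybenzene-1,3-dicarbaldehyde (diformylphloroglucinol) | O=Cc1c(O)cc(O)c(C=O)c1O | starting material
7 | 3-methylbutanal (isovaleraldehyde) | CC(C)CC=O | starting material
8 | 1-[(5R,10R)-10-methyl-7-(propan-2-yl)spiro[4.5]deca-1,6-dien-1-yl]pyrrolidine | C1CCN(C1)C1=CCC[C@@]12C=C(C(C)C)CC[C@H]2C | intermediate
9 | 2,4-dihydroxy-5-(3-methylbutylidene)-6-oxocyclohexa-1,3-diene-1,3-dicarbaldehyde (o-quinone methide) | CC(C)CC=C1C(=O)C(C=O)=C(O)C(C=O)=C1O | intermediate
10 | [4+2] adduct: cis-fused 2-(pyrrolidin-1-yl)chroman N,O-ketal, (1S,2R,5R,10R,1″R), ring oxygen and C1″ on the C6 face, isobutyl cis to nitrogen | CC(C)C[C@H]1c2c(O)c(C=O)c(O)c(C=O)c2O[C@@]2(N3CCCC3)[C@@H]1CC[C@@]21C=C(C(C)C)CC[C@H]1C | intermediate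
11 | 2,4,6-trihydroxy-5-{(1R)-3-methyl-1-[(2R,5R,10R)-10-methyl-1-oxo-7-(propan-2-yl)spiro[4.5]dec-6-en-2-yl]butyl}benzene-1,3-dicarbaldehyde (C2 epimerisable; in equilibrium with its hemiketal) | CC(C)C[C@@H](c1c(O)c(C=O)c(O)c(C=O)c1O)[C@H]1CC[C@@]2(C=C(C(C)C)CC[C@H]2C)C1=O | intermediate
12 | 2,4,6-trihydroxy-5-{(1S)-1-[(2S,5R,10R)-2,10-dimethyl-1-oxo-7-(propan-2-yl)spiro[4.5]dec-6-en-2-yl]-3-methylbutyl}benzene-1,3-dicarbaldehyde (same spatial arrangement at C1″ as in 11; the descriptor changes by priority only) | CC(C)C[C@@H](c1c(O)c(C=O)c(O)c(C=O)c1O)[C@]1(C)CC[C@@]2(C=C(C(C)C)CC[C@H]2C)C1=O | intermediate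
13 | 2,4,6-trihydroxy-5-{(1R)-1-[(1R,2S,5R,10R)-1-hydroxy-2,10-dimethyl-7-(propan-2-yl)spiro[4.5]dec-6-en-2-yl]-3-methylbutyl}benzene-1,3-dicarbaldehyde | CC(C)C[C@@H](c1c(O)c(C=O)c(O)c(C=O)c1O)[C@]1(C)CC[C@@]2(C=C(C(C)C)CC[C@H]2C)[C@@H]1O | intermediate
14 | CNP0121396.1: cis-fused chroman-dicarbaldehyde, (1R,2S,5R,10R,1″R); ring oxygen on C1 and C1″ on C2 both on the C10 face, C2-methyl on the C6 face, isobutyl trans to the C2-methyl | CC(C)C[C@H]1c2c(O)c(C=O)c(O)c(C=O)c2O[C@@H]2[C@@]1(C)CC[C@@]21C=C(C(C)C)CC[C@H]1C | target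

**Step count and risks**
Total steps: 7. Longest linear sequence: 7 (1 → 14; 6 and 7 are bought and enter at step 5).

The three steps most likely to fail are steps 5, 6 and 7.

Step 5 can fail through competing enamine formation from the aldehyde or through poor facial/endo selectivity, which would give the wrong C1″ epimer. The fallback sets out from 5 and returns at 11. Ketone 5 is converted with i-Pr3SiOTf and Et3N into the triisopropylsilyl enol ether F1. F1 is used in an amine-free domino Knoevenagel / hetero-Diels–Alder reaction with 6 and 7 (ethylenediammonium diacetate catalyst, MeCN, rt), a concerted endo cycloaddition on the C6 face that gives the silyl ketal cycloadduct F2. Mild hydrolysis (aq. AcOH, THF) opens F2 to 11.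

Step 6 can fail at the tetra-anion stage (solubility, O-methylation) or through hydride attack on the formyl groups. The fallback sets out from 11 and returns at 12. The three phenols are capped (MOMCl, i-Pr2NEt) to give the tris(methoxymethyl) ether F3. Its ketone enolate (KH, THF) is methylated with MeI under the same facial control to give the C2-methylated tris(methoxymethyl) ether F4. HCl in MeOH releases 12, which is then taken through the hydride stage of step 6 (three equivalents of KN(SiMe3)2, then LiAlH4).

Step 7 is the new reaction; it can fail by elimination or skeletal rearrangement of the cyclopropylcarbinyl cation before the phenol captures it. The fallback uses known chemistry, sets out from 12 (isolated by leaving out the hydride stage of step 6) and returns at 14. Silylation (Me3SiCl, (Me3Si)2NH) gives the tris(trimethylsilyl) ether F5. The established silyl ether / ketone reductive etherification (Me3SiOTf cat., Et3SiH, CH2Cl2, −78 → −30 °C) closes the pyran through the cyclic aryl oxocarbenium ion, with hydride delivered syn to the C2 methyl (cis fusion), to give the bis(trimethylsilyl) ether of the chroman F6. K2CO3 in MeOH removes the silyl groups to give 14.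

**Further compounds**
F1 | step 5 | triisopropyl{[(5R,10R)-10-methyl-7-(propan-2-yl)spiro[4.5]deca-1,6-dien-1-yl]oxy}silane | CC(C)[Si](C(C)C)(C(C)C)OC1=CCC[C@@]12C=C(C(C)C)CC[C@H]2C
F2 | step 5 | silyl ketal cycloadduct, 2-(triisopropylsilyloxy) analogue of 10 (1R,2R,5R,10R,1″R) | CC(C)C[C@H]1c2c(O)c(C=O)c(O)c(C=O)c2O[C@@]2(O[Si](C(C)C)(C(C)C)C(C)C)[C@@H]1CC[C@@]21C=C(C(C)C)CC[C@H]1C
F3 | step 6 | tris(methoxymethyl) ether of 11 | CC(C)C[C@@H](c1c(OCOC)c(C=O)c(OCOC)c(C=O)c1OCOC)[C@H]1CC[C@@]2(C=C(C(C)C)CC[C@H]2C)C1=O
F4 | step 6 | tris(methoxymethyl) ether of 12 | CC(C)C[C@@H](c1c(OCOC)c(C=O)c(OCOC)c(C=O)c1OCOC)[C@]1(C)CC[C@@]2(C=C(C(C)C)CC[C@H]2C)C1=O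
F5 | step 7 | tris(trimethylsilyl) ether of 12 | CC(C)C[C@@H](c1c(O[Si](C)(C)C)c(C=O)c(O[Si](C)(C)C)c(C=O)c1O[Si](C)(C)C)[C@]1(C)CC[C@@]2(C=C(C(C)C)CC[C@H]2C)C1=O
F6 | step 7 | bis(trimethylsilyl) ether of 14 | CC(C)C[C@H]1c2c(O[Si](C)(C)C)c(C=O)c(O[Si](C)(C)C)c(C=O)c2O[C@@H]2[C@@]1(C)CC[C@@]21C=C(C(C)C)CC[C@H]1C
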